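**Retrosynthetic overview**

1. Target 20 ⇐ hydroquinone triol 19 (mild oxidation) ⇐ tribenzyl (3S)-isoflavan 18 (global hydrogenolysis): the ring B quinone and the C8 phenol of ring A are both unmasked last.
2. C3–H ⇐ iridium-catalysed asymmetric hydrogenation of the C3=C4 bond of the 3-aryl-2H-chromene 17.
3. Pyran ring of 17 ⇐ one-pot (3+3) union of ring A phenol 5 with α-arylacrolein 14 on a phenylboronic acid template: C4–C4a by boron-tethered ortho-hydroxyalkylation, O1–C2 by oxa-6π electrocyclisation of the ortho-quinone methide. The 1,3,2-dioxaborin ring is a temporary tether, not present in the target, and is lost in the same flask.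
4. Enabling feature: in ring A the pyran oxygen O1 on C8a is flanked by C4a, its only hydrogen-bearing ortho carbon (C8 carries oxygen), and C4a lies para to the C7 methoxy group. O1 and C4a can therefore be clamped by boron as a 1,3-dinucleophile onto the three-carbon unit C2–C3–C4, which already carries ring B on C3.
5. Ring order: rings A (from 1) and B (from 6) enter as arenes; the pyran ring is the only ring formed (step 8); the C3 stereocentre follows (step 9), the quinone last (step 10).

Key step: step 8

Assumption: chroman numbering (O1, C2, C3, C4, C4a, C5 to C8, C8a; ring B primed) is used throughout; 1, 6 and 10 are taken as catalogue compounds; in step 9 the catalyst antipode that gives (3S) is meant, written here as the (R)-ligand complex (BArF = B[3,5-(CF3)2C6H3]4), and its sense of induction has to be confirmed on the first run.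

**Route**

Step 1
Reactants: 1 2,3,4-trimethoxybenzaldehyde
Product: 2 2-hydroxy-3,4-dimethoxybenzaldehyde
Conditions: BCl3 (1.1 equiv), CH2Cl2, 0 °C to rt; aqueous work-up
Reagents that add atoms: none
Why: Chelation-controlled ether cleavage: BCl3 is held between the aldehyde oxygen and the ortho methoxy oxygen, so only the 2-methoxy group should be cleaved.

Step 2
Reactants: 2 2-hydroxy-3,4-dimethoxybenzaldehyde
Product: 3 2-(benzyloxy)-3,4-dimethoxybenzaldehyde
Conditions: BnBr, K2CO3, DMF, 50 °C
Reagents that add atoms: benzyl bromide, BrCc1ccccc1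
Why: Williamson etherification of the acidic salicylaldehyde-type phenol; the benzyl group will later become the C8 hydroxyl.

Step 3
Reactants: 3 2-(benzyloxy)-3,4-dimethoxybenzaldehyde
Product: 5 2-(benzyloxy)-3,4-dimethoxyphenol, via aryl formate 4 (not isolated)
Conditions: mCPBA, CH2Cl2, 0 °C to rt; aq. NaHCO3 wash; then K2CO3 (cat.), MeOH, rt
Reagents that add atoms: 3-chloroperbenzoic acid, OOC(=O)c1cccc(Cl)c1
Why: Dakin-type Baeyer–Villiger oxidation: the electron-rich aryl group (ortho and para alkoxy) migrates to give the formate, which mild methanolysis converts into the phenol.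

Step 4
Reactants: 6 2,3-dimethoxy-1,4-benzoquinone
Product: 8 1,4-bis(benzyloxy)-2,3-dimethoxybenzene, via hydroquinone 7 (not isolated)
Conditions: H2 (1 atm), 10% Pd/C, EtOAc, rt; filter under N2, evaporate; then BnBr, K2CO3, DMF, 50 °C
Reagents that add atoms: benzyl bromide, BrCc1ccccc1
Why: Catalytic hydrogenation of the quinone to the air-sensitive hydroquinone followed directly by double Williamson benzylation should give the symmetric diether that masks the future quinone.

Step 5
Reactants: 8 1,4-bis(benzyloxy)-2,3-dimethoxybenzene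
Product: 9 1,4-bis(benzyloxy)-5-bromo-2,3-dimethoxybenzene
Conditions: NBS (1.0 equiv), MeCN, 0 °C to rt, dark
Reagents that add atoms: N-bromosuccinimide, BrN1C(=O)CCC1=O
Why: Electrophilic aromatic bromination of a tetraalkoxybenzene; the two free positions are equivalent by symmetry, so a single monobromide should form.

Step 6
Reactants: 9 1,4-bis(benzyloxy)-5-bromo-2,3-dimethoxybenzene; 10 2-bromo-3,3-diethoxyprop-1-ene
Product: 13 1,4-bis(benzyloxy)-5-(3,3-diethoxyprop-1-en-2-yl)-2,3-dimethoxybenzene, via aryllithium 11 (not isolated), via arylzinc chloride 12 (not isolated)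
Conditions: n-BuLi, THF, −78 °C; ZnCl2, −78 °C to rt; then 10, Pd(PPh3)4 (3 mol %), THF, 50 °C
Reagents that add atoms: none
Why: Bromine–lithium exchange at −78 °C, transmetalation to zinc and Negishi coupling with the 1,1-disubstituted vinyl bromide should install the acrolein unit in acetal-masked form.

Step 7
Reactants: 13 1,4-bis(benzyloxy)-5-(3,3-diethoxyprop-1-en-2-yl)-2,3-dimethoxybenzene
Product: 14 2-[2,5-bis(benzyloxy)-3,4-dimethoxyphenyl]prop-2-enal
Conditions: 1 M aq. HCl, THF, 0 °C; cold extractive work-up; used at once as a toluene solution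
Reagents that add atoms: water, O
Why: Acid-catalysed hydrolysis of the allylic acetal through the conjugated oxocarbenium ion is fast at 0 °C; the enal is used at once because α-arylacroleins self-condense on standing.

Step 8
Reactants: 5 2-(benzyloxy)-3,4-dimethoxyphenol; 14 2-[2,5-bis(benzyloxy)-3,4-dimethoxyphenyl]prop-2-enal
Product: 17 8-(benzyloxy)-3-[2,5-bis(benzyloxy)-3,4-dimethoxyphenyl]-6,7-dimethoxy-2H-chromene, via dioxaborin 15 (not isolated), via ortho-quinone methide 16 (not isolated)
Conditions: PhB(OH)2 (1.1 equiv), EtCO2H (0.3 equiv), toluene, reflux, Dean–Stark; 14 added over 2 h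
Reagents that add atoms: none
Why: PhB(OH)2 condenses with the phenolic OH of 5 and the carbonyl oxygen of 14 into a mixed boronate, in which the aldehyde carbon is delivered through a six-membered boron-bridged transition state to the only unsubstituted ortho carbon of the phenol (C4–C4a) to give dioxaborin 15; at reflux 15 expels PhBO to the ortho-quinone methide 16, whose s-cis 1-oxatriene closes by thermal oxa-6π electrocyclisation (O1–C2). The closest known reaction type is the phenylboronic acid-mediated ortho-specific condensation of phenols with α,β-unsaturated aldehydes to 2H-chromenes. Ring closures: the temporary dioxaborin ring closes by templated ortho-hydroxyalkylation, the pyran ring by disrotatory 6π electrocyclisation of O1=C8a–C4a=C4–C3=C2. No stereocentre is formed; C3 is left as the prochiral sp2 carbon of a trisubstituted olefin for step 9. The step needs C- over O-alkylation, 1,2- over 1,4-addition and attack at C4a instead of C5; the boron tether should secure all three, helped by the benzyloxy group on the other ortho carbon and the para methoxy group that activates C4a.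

Step 9
Reactants: 17 8-(benzyloxy)-3-[2,5-bis(benzyloxy)-3,4-dimethoxyphenyl]-6,7-dimethoxy-2H-chromene
Product: 18 (3S)-8-(benzyloxy)-3-[2,5-bis(benzyloxy)-3,4-dimethoxyphenyl]-6,7-dimethoxy-3,4-dihydro-2H-chromene
Conditions: [Ir(cod)((R)-tBu-PHOX)]BArF (2 mol %), H2 (50 bar), CH2Cl2, rt
Reagents that add atoms: none
Why: Asymmetric hydrogenation of an unfunctionalised trisubstituted cyclic olefin with a cationic iridium phosphine–oxazoline catalyst, a reaction type established for 3-aryl-2H-chromenes; the chiral ligand selects the olefin face and so sets C3 as (S), and benzyl ethers are inert to the homogeneous catalyst.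

Step 10
Reactants: 18 (3S)-8-(benzyloxy)-3-[2,5-bis(benzyloxy)-3,4-dimethoxyphenyl]-6,7-dimethoxy-3,4-dihydro-2H-chromene
Product: 20 5-[(3S)-8-hydroxy-6,7-dimethoxy-3,4-dihydro-2H-chromen-3-yl]-2,3-dimethoxycyclohexa-2,5-diene-1,4-dione, via hydroquinone 19 (not isolated)
Conditions: H2 (1 atm), 10% Pd/C, EtOAc/MeOH, rt; filter under Ar; then Ag2O (1.1 equiv), Et2O/EtOAc, 0 °C to rt
Reagents that add atoms: none
Why: Hydrogenolysis should remove the three benzyl ethers without touching the chroman C–O bond (C2 is not benzylic), and Ag2O should oxidise the electron-rich 2,3-dimethoxyhydroquinone to the para-quinone at a potential well below that needed for the ring A monophenol, under neutral conditions that leave C3 untouched.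

**Compound list**

1 | 2,3,4-trimethoxybenzaldehyde | COc1ccc(C=O)c(OC)c1OC | starting material
2 | 2-hydroxy-3,4-dimethoxybenzaldehyde | COc1ccc(C=O)c(O)c1OC | intermediate
3 | 2-(benzyloxy)-3,4-dimethoxybenzaldehyde | COc1ccc(C=O)c(OCc2ccccc2)c1OC | intermediate
4 | 2-(benzyloxy)-3,4-dimethoxyphenyl formate (not isolated) | COc1ccc(OC=O)c(OCc2ccccc2)c1OC | intermediate
5 | 2-(benzyloxy)-3,4-dimethoxyphenol | COc1ccc(O)c(OCc2ccccc2)c1OC | intermediate
6 | 2,3-dimethoxy-1,4-benzoquinone | COC1=C(OC)C(=O)C=CC1=O | starting material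
7 | 2,3-dimethoxybenzene-1,4-diol (not isolated) | COc1c(O)ccc(O)c1OC | intermediate
8 | 1,4-bis(benzyloxy)-2,3-dimethoxybenzene | COc1c(OCc2ccccc2)ccc(OCc2ccccc2)c1OC | intermediate
9 | 1,4-bis(benzyloxy)-5-bromo-2,3-dimethoxybenzene | COc1c(OCc2ccccc2)cc(Br)c(OCc2ccccc2)c1OC | intermediate
10 | 2-bromo-3,3-diethoxyprop-1-ene | C=C(Br)C(OCC)OCC | starting material
11 | [2,5-bis(benzyloxy)-3,4-dimethoxyphenyl]lithium (not isolated) | [Li]c1cc(OCc2ccccc2)c(OC)c(OC)c1OCc1ccccc1 | intermediate
12 | [2,5-bis(benzyloxy)-3,4-dimethoxyphenyl]zinc chloride (not isolated) | Cl[Zn]c1cc(OCc2ccccc2)c(OC)c(OC)c1OCc1ccccc1 | intermediate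
13 | 1,4-bis(benzyloxy)-5-(3,3-diethoxyprop-1-en-2-yl)-2,3-dimethoxybenzene | C=C(C(OCC)OCC)c1cc(OCc2ccccc2)c(OC)c(OC)c1OCc1ccccc1 | intermediate
14 | 2-[2,5-bis(benzyloxy)-3,4-dimethoxyphenyl]prop-2-enal | C=C(C=O)c1cc(OCc2ccccc2)c(OC)c(OC)c1OCc1ccccc1 | intermediate
15 | 8-(benzyloxy)-4-{1-[2,5-bis(benzyloxy)-3,4-dimethoxyphenyl]ethenyl}-6,7-dimethoxy-2-phenyl-4H-1,3,2-benzodioxaborinine (racemic, not isolated) | C=C(c1cc(OCc2ccccc2)c(OC)c(OC)c1OCc1ccccc1)C1OB(c2ccccc2)Oc2c1cc(OC)c(OC)c2OCc1ccccc1 | intermediate
16 | 2-(benzyloxy)-6-{2-[2,5-bis(benzyloxy)-3,4-dimethoxyphenyl]prop-2-en-1-ylidene}-3,4-dimethoxycyclohexa-2,4-dien-1-one (olefin geometry not specified, not isolated) | C=C(C=C1C=C(OC)C(OC)=C(OCc2ccccc2)C1=O)c1cc(OCc2ccccc2)c(OC)c(OC)c1OCc1ccccc1 | intermediate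
17 | 8-(benzyloxy)-3-[2,5-bis(benzyloxy)-3,4-dimethoxyphenyl]-6,7-dimethoxy-2H-chromene | C1(=Cc2cc(OC)c(OC)c(OCc3ccccc3)c2OC1)c1cc(OCc2ccccc2)c(OC)c(OC)c1OCc1ccccc1 | intermediate
18 | (3S)-8-(benzyloxy)-3-[2,5-bis(benzyloxy)-3,4-dimethoxyphenyl]-6,7-dimethoxy-3,4-dihydro-2H-chromene | COc1c(OC)c(OCc2ccccc2)c(cc1OCc1ccccc1)[C@H]1COc2c(cc(OC)c(OC)c2OCc2ccccc2)C1 | intermediate
19 | 2-[(3S)-8-hydroxy-6,7-dimethoxy-3,4-dihydro-2H-chromen-3-yl]-5,6-dimethoxybenzene-1,4-diol (not isolated) | COc1c(OC)c(O)c(cc1O)[C@H]1COc2c(cc(OC)c(OC)c2O)C1 | intermediate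
20 | 5-[(3S)-8-hydroxy-6,7-dimethoxy-3,4-dihydro-2H-chromen-3-yl]-2,3-dimethoxycyclohexa-2,5-diene-1,4-dione | COC1=C(OC)C(=O)C([C@H]2COc3c(cc(OC)c(OC)c3O)C2)=CC1=O | target

**Count and risks**

Total step count: 10. Longest linear sequence: 7 steps (steps 4 to 10, from 6 to 20).

Steps most likely to fail:

Step 8. The templated ortho-attack on the conjugated, α-branched aldehyde may be outrun by uncatalysed conjugate addition of the phenol or by hetero-Diels–Alder self-dimerisation of 14. The fallback sets out from 5 and 14 and comes back at 17, and makes the two bonds one after the other by polar chemistry. Base-catalysed oxa-Michael addition of 5 to 14 (DABCO cat., MeCN, rt) should give the racemic 3-aryloxy-2-arylpropanal F1. Amberlyst-15 in toluene at 60 °C should then close the ring by Friedel–Crafts attack of C4a on the aldehyde to the chroman-4-ol F2 (diastereomer mixture, not isolated), which loses water to chromene 17.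

Step 9. Facial selectivity may be poor, or turnover slow, because the ortho-benzyloxy group twists ring B out of the olefin plane. The fallback sets out from 17 and comes back at 19, and sets C3 by dynamic kinetic resolution instead. Hydroboration–oxidation of 17 (BH3·THF; then NaOH, H2O2) should give the racemic trans-isoflavan-4-ol F3, and Dess–Martin periodinane the racemic isoflavanone F4. C3 of F4 epimerises through the enol under the basic medium of a Noyori-type transfer hydrogenation (RuCl(p-cymene)[(S,S)-TsDPEN], HCO2H/Et3N), so both enantiomers should funnel into the cis-(3S,4S)-isoflavan-4-ol F5. Hydrogenolysis under neutral conditions (H2, Pd(OH)2/C, EtOAc/EtOH) should remove the benzylic C4 hydroxyl together with the three benzyl groups and give 19, which is oxidised as in step 10.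

Step 7. The enal 14 may be lost by self-condensation during concentration and storage. The fallback sets out from 13 and comes back at 14, and keeps the three-carbon unit at the alcohol oxidation level. Acetal 13 is hydrolysed as in step 7 and the cold, dilute enal solution is reduced at once (NaBH4, CeCl3·7H2O, MeOH, 0 °C) to the stable allylic alcohol F6. Just before step 8, MnO2 in toluene at rt oxidises F6 back to 14, and the filtered dry solution is used without concentration.

Further compounds
F1 | step 8 | 3-[2-(benzyloxy)-3,4-dimethoxyphenoxy]-2-[2,5-bis(benzyloxy)-3,4-dimethoxyphenyl]propanal (racemic) | O=CC(COc1ccc(OC)c(OC)c1OCc1ccccc1)c1cc(OCc2ccccc2)c(OC)c(OC)c1OCc1ccccc1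
F2 | step 8 | 8-(benzyloxy)-3-[2,5-bis(benzyloxy)-3,4-dimethoxyphenyl]-6,7-dimethoxy-3,4-dihydro-2H-chromen-4-ol (diastereomer mixture, not isolated) | OC1c2cc(OC)c(OC)c(OCc3ccccc3)c2OCC1c1cc(OCc2ccccc2)c(OC)c(OC)c1OCc1ccccc1
F3 | step 9 | trans-8-(benzyloxy)-3-[2,5-bis(benzyloxy)-3,4-dimethoxyphenyl]-6,7-dimethoxy-3,4-dihydro-2H-chromen-4-ol (racemic; the (3S,4R) enantiomer is drawn) | COc1c(OC)c(OCc2ccccc2)c(cc1OCc1ccccc1)[C@H]1COc2c(cc(OC)c(OC)c2OCc2ccccc2)[C@@H]1O
F4 | step 9 | 8-(benzyloxy)-3-[2,5-bis(benzyloxy)-3,4-dimethoxyphenyl]-6,7-dimethoxy-2,3-dihydro-4H-chromen-4-one (racemic) | COc1c(OC)c(OCc2ccccc2)c(cc1OCc1ccccc1)C1COc2c(cc(OC)c(OC)c2OCc2ccccc2)C1=O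
F5 | step 9 | (3S,4S)-8-(benzyloxy)-3-[2,5-bis(benzyloxy)-3,4-dimethoxyphenyl]-6,7-dimethoxy-3,4-dihydro-2H-chromen-4-ol (cis) | COc1c(OC)c(OCc2ccccc2)c(cc1OCc1ccccc1)[C@H]1COc2c(cc(OC)c(OC)c2OCc2ccccc2)[C@H]1O
F6 | step 7 | 2-[2,5-bis(benzyloxy)-3,4-dimethoxyphenyl]prop-2-en-1-ol | C=C(CO)c1cc(OCc2ccccc2)c(OC)c(OC)c1OCc1ccccc1
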